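**Plan**
- Retrosynthesis first masks the three phenols: the 3'- and 5'-OH of ring B as benzyl ethers and the 5-OH of ring A as its methyl ether. Ring C is then cut in one operation at C4a–C4, C4–C3 and O1–C2.
- This cut is available because ring C is a 4-pyranone whose carbonyl carbon C4 sits between arene carbon C4a and C3, while O1 is the phenolic oxygen on C8a. C4 is therefore carbon monoxide, C2–C3 an arylacetylene, and ring A an ortho-iodophenol.
- Forward, the ring A piece comes from mono-iodination of symmetric 3,4,5-trimethoxyphenol. The ring B alkyne comes from 2,4-dihydroxybenzaldehyde by benzylation, Baeyer–Villiger oxidation with methanolysis, magnesium-directed ortho-formylation, O-methylation and Ohira–Bestmann homologation.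
- The two pieces and CO are joined by a palladium-catalysed carbonylative annulation that builds ring C, the only ring made. BCl3 then removes both benzyl groups and the chelated 5-O-methyl group.
- The target has no stereocentre. The control needed is regiochemical: symmetry of the phenol, chelation in the formylation, and chelation in the final demethylation.

Key step: step 7

Remark: flavone numbering is used (ring A C4a–C8a, ring C O1–C4, ring B primed locants); the E geometry drawn for the transient enaminone of the key step is of no consequence, since it is lost on ring closure.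

**Route**

Step 1
Reactants: 1 3,4,5-trimethoxyphenol
Product: 2 2-iodo-3,4,5-trimethoxyphenol
Conditions: NIS (1.0 equiv), MeCN, 0 °C, dark
Reagents that add atoms: N-iodosuccinimide, O=C1CCC(=O)N1I
Why: Electrophilic aromatic iodination of a strongly activated phenol; the para position carries a methoxy group and the two ortho positions are equivalent by symmetry, so one equivalent of NIS at low temperature should give a single mono-iodide.

Step 2
Reactants: 3 2,4-dihydroxybenzaldehyde; 4 benzyl bromide
Product: 5 2,4-bis(benzyloxy)benzaldehyde
Conditions: BnBr (2.4 equiv), K2CO3, DMF, 60 °C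
Reagents that add atoms: benzyl bromide (4), BrCc1ccccc1
Why: Williamson ether synthesis; excess benzyl bromide and mild heating should alkylate both phenols, including the hydrogen-bonded 2-OH, while the aldehyde is inert to K2CO3.

Step 3
Reactants: 5 2,4-bis(benzyloxy)benzaldehyde
Product: 7 2,4-bis(benzyloxy)phenol, via aryl formate 6 (not isolated)
Conditions: mCPBA, CH2Cl2, 0 °C → rt; aq. Na2SO3/NaHCO3 wash; then K2CO3, MeOH, rt
Reagents that add atoms: meta-chloroperoxybenzoic acid, OOC(=O)c1cccc(Cl)c1
Why: Baeyer–Villiger oxidation in which the electron-rich 2,4-dialkoxyaryl group migrates in preference to hydrogen (Dakin-type outcome), followed by transesterification of the formate with methanol, which should free the phenol without touching the benzyl ethers.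

Step 4
Reactants: 7 2,4-bis(benzyloxy)phenol
Product: 9 3,5-bis(benzyloxy)-2-hydroxybenzaldehyde, via hydroxymethylphenol 8 (not isolated)
Conditions: MgCl2 (anhydrous), Et3N, (CH2O)n, THF, reflux; then 1 M HCl
Reagents that add atoms: paraformaldehyde (as formaldehyde), C=O
Why: Magnesium-mediated ortho-formylation (Casnati–Skattebøl reaction): formaldehyde is delivered inside the magnesium phenoxide chelate to the only free ortho carbon, C6, and the hydroxymethyl intermediate is oxidised by hydride transfer to a second formaldehyde, so the otherwise more nucleophilic C5 should not be attacked.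

Step 5
Reactants: 9 3,5-bis(benzyloxy)-2-hydroxybenzaldehyde
Product: 10 3,5-bis(benzyloxy)-2-methoxybenzaldehyde
Conditions: MeI, K2CO3, DMF, rt
Reagents that add atoms: iodomethane, CI
Why: Williamson O-methylation of the only free phenol, which should proceed cleanly in DMF although the OH is hydrogen-bonded to the aldehyde.

Step 6
Reactants: 10 3,5-bis(benzyloxy)-2-methoxybenzaldehyde
Product: 11 1,5-bis(benzyloxy)-3-ethynyl-2-methoxybenzene
Conditions: dimethyl (1-diazo-2-oxopropyl)phosphonate, K2CO3, MeOH, 0 °C → rt
Reagents that add atoms: dimethyl (1-diazo-2-oxopropyl)phosphonate, CC(=O)C(=[N+]=[N-])P(=O)(OC)OC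
Why: Seyferth–Gilbert homologation in its Ohira–Bestmann form; the non-enolisable aryl aldehyde should react with the diazomethylphosphonate anion generated by K2CO3/MeOH to give the terminal alkyne by loss of dinitrogen and 1,2-hydrogen shift, under conditions mild enough for all ether groups.

Step 7
Reactants: 2 2-iodo-3,4,5-trimethoxyphenol; 11 1,5-bis(benzyloxy)-3-ethynyl-2-methoxybenzene; 12 carbon monoxide
Product: 15 2-[3,5-bis(benzyloxy)-2-methoxyphenyl]-5,6,7-trimethoxychromen-4-one, via hydroxyaryl ynone 13 (not isolated), via diethylamino enone 14 (not isolated)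
Conditions: PdCl2(PPh3)2 (5 mol %), CO (20 bar), Et2NH, 120 °C, autoclave
Reagents that add atoms: carbon monoxide (12), [C-]#[O+]
Why: PdCl2(PPh3)2 is reduced in the flask to zerovalent palladium, which inserts into the C–I bond of 2; CO insertion gives an aroyl complex of divalent palladium, and coupling with the acetylide that diethylamine generates from 11 forms C4a–C4 and C4–C3 in ynone 13. Diethylamine then adds to the ynone to give enaminone 14, and the phenol oxygen on C8a attacks the amine-bearing carbon and expels the amine, which forms O1–C2 and closes ring C by a 6-endo addition–elimination. The closest known reaction type is the palladium-catalysed carbonylative Sonogashira annulation of ortho-iodophenols with terminal arylacetylenes to flavones. No stereocentre is formed. The step needs carbonylation to outpace direct alkynylation (which would lead to a 2-arylbenzofuran) and amide formation, and 6-endo to outpace 5-exo closure (aurone); CO pressure without a copper co-catalyst keeps the arylpalladium species on the acyl path, CO insertion relieves the crowding at the palladium flanked by OH and OMe, and the secondary amine routes the closure through the enaminone, whose electrophilic carbon is the one that becomes C2. The oxygenation pattern of ring A is not in question, because phenol 1 is symmetric and 2 has a single C–I bond ortho to its only hydroxyl.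

Step 8
Reactants: 15 2-[3,5-bis(benzyloxy)-2-methoxyphenyl]-5,6,7-trimethoxychromen-4-one
Product: 16 2-(3,5-dihydroxy-2-methoxyphenyl)-5-hydroxy-6,7-dimethoxychromen-4-one
Conditions: BCl3 (1 M in CH2Cl2, excess), pentamethylbenzene, CH2Cl2, −78 → 0 °C; then MeOH, aq. HCl
Reagents that add atoms: none
Why: Lewis acid ether cleavage: BCl3 with pentamethylbenzene as a non-basic benzyl cation scavenger should remove both aryl benzyl ethers at −78 °C, and on warming the boron chelated between the C4 carbonyl and the peri 5-oxygen should cleave only that methyl ether, the 6-, 7- and 2'-methoxy groups lacking such a chelate.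

**Compound list**

1 | 3,4,5-trimethoxyphenol | COc1cc(O)cc(OC)c1OC | starting material
2 | 2-iodo-3,4,5-trimethoxyphenol | COc1cc(O)c(I)c(OC)c1OC | intermediate
3 | 2,4-dihydroxybenzaldehyde | O=Cc1ccc(O)cc1O | starting material
4 | benzyl bromide | BrCc1ccccc1 | starting material
5 | 2,4-bis(benzyloxy)benzaldehyde | O=Cc1ccc(OCc2ccccc2)cc1OCc1ccccc1 | intermediate
6 | 2,4-bis(benzyloxy)phenyl formate (not isolated) | O=COc1ccc(OCc2ccccc2)cc1OCc1ccccc1 | intermediate
7 | 2,4-bis(benzyloxy)phenol | Oc1ccc(OCc2ccccc2)cc1OCc1ccccc1 | intermediate
8 | 2,4-bis(benzyloxy)-6-(hydroxymethyl)phenol (not isolated; present as its magnesium phenoxide) | OCc1cc(OCc2ccccc2)cc(OCc2ccccc2)c1O | intermediate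
9 | 3,5-bis(benzyloxy)-2-hydroxybenzaldehyde | O=Cc1cc(OCc2ccccc2)cc(OCc2ccccc2)c1O | intermediate
10 | 3,5-bis(benzyloxy)-2-methoxybenzaldehyde | O=Cc1cc(OCc2ccccc2)cc(OCc2ccccc2)c1OC | intermediate
11 | 1,5-bis(benzyloxy)-3-ethynyl-2-methoxybenzene | C#Cc1cc(OCc2ccccc2)cc(OCc2ccccc2)c1OC | intermediate
12 | carbon monoxide | [C-]#[O+] | starting material
13 | 3-[3,5-bis(benzyloxy)-2-methoxyphenyl]-1-(2-hydroxy-4,5,6-trimethoxyphenyl)prop-2-yn-1-one (not isolated) | COc1cc(O)c(C(=O)C#Cc2cc(OCc3ccccc3)cc(OCc3ccccc3)c2OC)c(OC)c1OC | intermediate
14 | (E)-3-[3,5-bis(benzyloxy)-2-methoxyphenyl]-3-(diethylamino)-1-(2-hydroxy-4,5,6-trimethoxyphenyl)prop-2-en-1-one (not isolated) | CCN(CC)/C(c1cc(OCc2ccccc2)cc(OCc2ccccc2)c1OC)=C/C(=O)c1c(O)cc(OC)c(OC)c1OC | intermediate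
15 | 2-[3,5-bis(benzyloxy)-2-methoxyphenyl]-5,6,7-trimethoxychromen-4-one | COc1cc2oc(-c3cc(OCc4ccccc4)cc(OCc4ccccc4)c3OC)cc(=O)c2c(OC)c1OC | intermediate
16 | 2-(3,5-dihydroxy-2-methoxyphenyl)-5-hydroxy-6,7-dimethoxychromen-4-one | COc1cc2oc(-c3cc(O)cc(O)c3OC)cc(=O)c2c(O)c1OC | target

**Count**

Total steps: 8. Longest linear sequence: 7 steps (steps 2 to 8, from 2,4-dihydroxybenzaldehyde); step 1 is a one-step side branch.

**Steps most likely to fail**

1. Step 7. Oxidative addition at the hindered, electron-rich C–I bond may be slow. Capture of the aroylpalladium species by diethylamine, copper-free direct alkynylation followed by cycloisomerisation, or 5-exo closure of the ynone could then compete. The fallback builds ring C by chalcone chemistry and sets out from 1 and 10. Friedel–Crafts acetylation of 1 (AcOH, BF3·OEt2, 90 °C) should give 1-(6-hydroxy-2,3,4-trimethoxyphenyl)ethanone F1, again a single isomer by symmetry. Claisen–Schmidt condensation of this ketone with aldehyde 10 (KOH, EtOH, rt) should give (E)-3-[3,5-bis(benzyloxy)-2-methoxyphenyl]-1-(6-hydroxy-2,3,4-trimethoxyphenyl)prop-2-en-1-one F2. Oxidative cyclisation (catalytic I2, DMSO, 130 °C) then returns to the route at 15.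

2. Step 8. On warming with excess BCl3, cleavage may run on to the crowded 6- or 2'-methoxy group. Incomplete trapping of benzyl cations could also lead to benzylation of the electron-rich rings. The fallback separates the two events and sets out from 15. Hydrogenolysis (H2, 1 atm, Pd/C, EtOAc–MeOH, rt) should give 2-(3,5-dihydroxy-2-methoxyphenyl)-5,6,7-trimethoxychromen-4-one F3 without any carbocation. A limited amount of BCl3 (CH2Cl2, −40 → −10 °C), now needed only for the chelation-directed 5-O-demethylation, then returns to the route at 16.

3. Step 4. The benzyloxy oxygen next to the phenoxide may tie up magnesium and slow formaldehyde delivery. This would lead to incomplete conversion, O-methoxymethylation, or condensation of the hydroxymethyl intermediate with a second electron-rich ring. The fallback sets out from 7 and uses a boron tether. Phenylboronic acid, paraformaldehyde and catalytic propionic acid in refluxing toluene (Dean–Stark) should give 6,8-bis(benzyloxy)-2-phenyl-4H-1,3,2-benzodioxaborine F4, in which the new carbon can only be ortho to the phenol oxygen. Oxidative cleavage of the boronate (H2O2, THF, 0 °C) should release hydroxymethylphenol 8, this time isolated. Benzylic oxidation with MnO2 (CH2Cl2, rt) returns to the route at 9.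

**Further compounds**

F1 | step 7 | 1-(6-hydroxy-2,3,4-trimethoxyphenyl)ethanone | CC(=O)c1c(O)cc(OC)c(OC)c1OC
F2 | step 7 | (E)-3-[3,5-bis(benzyloxy)-2-methoxyphenyl]-1-(6-hydroxy-2,3,4-trimethoxyphenyl)prop-2-en-1-one | COc1cc(O)c(C(=O)/C=C/c2cc(OCc3ccccc3)cc(OCc3ccccc3)c2OC)c(OC)c1OC
F3 | step 8 | 2-(3,5-dihydroxy-2-methoxyphenyl)-5,6,7-trimethoxychromen-4-one | COc1cc2oc(-c3cc(O)cc(O)c3OC)cc(=O)c2c(OC)c1OC
F4 | step 4 | 6,8-bis(benzyloxy)-2-phenyl-4H-1,3,2-benzodioxaborine | c1ccc(cc1)B1OCc2cc(OCc3ccccc3)cc(OCc3ccccc3)c2O1
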